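**Plan**

1. Retrosynthetic cuts, in order: the 2'-O–Si bond; the prenyl C=C (back to a C6 allyl group); C4–C4a (ring C); O1–C2 (aryl ether); C3–C1' (ring B to the future C3); and the C6–allyl bond (back to C6–Br).
2. The key step rests on ring A: C4a is para to the C7 methoxy group and ortho to O1, so it is the most nucleophilic ring carbon and can be acylated by a C4 acyl group tethered through O1–C2–C3.
3. Forward: ring B is joined to a malonate, reduced to a prochiral 2-aryl-1,3-diol, desymmetrised, etherified with the ring-A phenol and oxidised to the acid. Ring C is then closed (the only ring formed), the allyl group is converted into prenyl by cross-metathesis and the silyl ether is removed.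
4. Stereochemistry: C3 is the only stereocentre. It is set by lipase monoacetylation of the prochiral diol, carried as a non-enolisable CH and then as an acid-level carbon, and becomes a ketone α-carbon only in the last three, base-free steps.
5. The alkene passes through the acylation as allyl and not as prenyl, because a trisubstituted alkene would be protonated by the HCl/Lewis acid pair set free in that step.

Key step: step 9

Remark: the target is taken as the (3S) enantiomer written in the SMILES; the lipase in step 4 is assumed to acetylate the enantiotopic arm that gives the (S)-monoacetate 6, and the route is written for that sense.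

**Route**

Step 1
Reactants: 1 2-bromo-5-methoxyphenol
Product: 2 (2-bromo-5-methoxyphenoxy)triisopropylsilane
Conditions: TIPSCl, imidazole, DMF, rt
Reagents that add atoms: triisopropylsilyl chloride, CC(C)[Si](Cl)(C(C)C)C(C)C
Why: Imidazole-promoted O-silylation of the phenol (silyl ether formation) installs a bulky TIPS group that should tolerate the base, hydride and Lewis acid to come and keep the 2'-oxygen from closing onto the later acyl group.

Step 2
Reactants: 2 (2-bromo-5-methoxyphenoxy)triisopropylsilane; 3 diethyl malonate
Product: 4 diethyl 2-[4-methoxy-2-(triisopropylsilyloxy)phenyl]malonate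
Conditions: Pd2(dba)3 (1.5 mol%), P(t-Bu)3·HBF4 (6 mol%), K3PO4, toluene, 70 °C
Reagents that add atoms: none
Why: Palladium-catalysed α-arylation of a malonate enolate (Buchwald–Hartwig-type enolate arylation) with a bulky electron-rich trialkylphosphine joins C1' of ring B to the future C3, the silyl ether being a spectator towards a heterogeneous phosphate base in toluene.

Step 3
Reactants: 4 diethyl 2-[4-methoxy-2-(triisopropylsilyloxy)phenyl]malonate
Product: 5 2-[4-methoxy-2-(triisopropylsilyloxy)phenyl]propane-1,3-diol
Conditions: LiAlH4, THF, 0 °C to rt; Rochelle salt work-up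
Reagents that add atoms: none
Why: Hydride reduction of both esters (LiAlH4 reduction of an aryl malonate) should give the prochiral 2-aryl-1,3-diol, and the aryl TIPS ether is expected to survive at or below room temperature.

Step 4
Reactants: 5 2-[4-methoxy-2-(triisopropylsilyloxy)phenyl]propane-1,3-diol
Product: 6 (2S)-3-hydroxy-2-[4-methoxy-2-(triisopropylsilyloxy)phenyl]propyl acetate
Conditions: lipase PS (Burkholderia cepacia, immobilised), vinyl acetate, t-BuOMe, rt; stopped at the monoacetate stage
Reagents that add atoms: vinyl acetate, CC(=O)OC=C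
Why: Enzymatic desymmetrisation by irreversible lipase transesterification with an enol ester acylates one enantiotopic hydroxymethyl group and so creates the only stereocentre (future C3), whose configuration is set by the preference of the enzyme for one prochiral arm.

Step 5
Reactants: 7 4-bromo-3-methoxyphenol; 8 allylboronic acid pinacol ester
Product: 9 4-allyl-3-methoxyphenol
Conditions: Pd(OAc)2 (2 mol%), SPhos (4 mol%), K3PO4, THF–H2O, 50 °C
Reagents that add atoms: none
Why: Suzuki–Miyaura coupling of the allyl boronate with the aryl bromide forms the C6–CH2 bond, with a dialkylbiarylphosphine ligand to secure oxidative addition into the electron-rich bromophenolate; an unsubstituted allyl group raises no α/γ question.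

Step 6
Reactants: 6 (2S)-3-hydroxy-2-[4-methoxy-2-(triisopropylsilyloxy)phenyl]propyl acetate; 9 4-allyl-3-methoxyphenol
Product: 10 (2S)-3-(4-allyl-3-methoxyphenoxy)-2-[4-methoxy-2-(triisopropylsilyloxy)phenyl]propyl acetate
Conditions: PPh3, DIAD, THF, 0 °C to rt
Reagents that add atoms: none
Why: Mitsunobu etherification of the primary alcohol with the phenol forms the future O1–C2 bond under neutral conditions that should not induce acetyl migration, and substitution takes place at CH2, so the stereocentre is not touched.

Step 7
Reactants: 10 (2S)-3-(4-allyl-3-methoxyphenoxy)-2-[4-methoxy-2-(triisopropylsilyloxy)phenyl]propyl acetate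
Product: 11 (2R)-3-(4-allyl-3-methoxyphenoxy)-2-[4-methoxy-2-(triisopropylsilyloxy)phenyl]propan-1-ol
Conditions: K2CO3 (cat.), MeOH, 0 °C
Reagents that add atoms: none
Why: Base-catalysed transesterification with methanol removes the acetate, while the hindered aryl TIPS ether and the non-enolisable stereocentre should be unaffected by catalytic carbonate at 0 °C (the descriptor changes to R only through the priority rules).

Step 8
Reactants: 11 (2R)-3-(4-allyl-3-methoxyphenoxy)-2-[4-methoxy-2-(triisopropylsilyloxy)phenyl]propan-1-ol
Product: 12 (2S)-3-(4-allyl-3-methoxyphenoxy)-2-[4-methoxy-2-(triisopropylsilyloxy)phenyl]propanoic acid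
Conditions: TEMPO (cat.), PhI(OAc)2 (2.2 equiv), MeCN–H2O (1:1), rt
Reagents that add atoms: water, O
Why: The TEMPO/PhI(OAc)2 oxoammonium oxidation takes the primary alcohol through the aldehyde hydrate to the acid in one pot under weakly acidic conditions, which should avoid base-induced epimerisation or loss of aryloxide from the transient α-aryl aldehyde and leave the terminal alkene and silyl ether intact.

Step 9
Reactants: 12 (2S)-3-(4-allyl-3-methoxyphenoxy)-2-[4-methoxy-2-(triisopropylsilyloxy)phenyl]propanoic acid
Product: 14 (3S)-6-allyl-7-methoxy-3-[4-methoxy-2-(triisopropylsilyloxy)phenyl]chroman-4-one, via acid chloride 13 (not isolated)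
Conditions: (COCl)2, DMF (cat.), CH2Cl2, 0 °C to rt, then evaporation; SnCl4 (1.2 equiv), CH2Cl2, −78 °C; cold pH 7 buffer quench
Reagents that add atoms: none
Why: Oxalyl chloride turns the acid into acyl chloride 13 without base, and SnCl4 then polarises the C–Cl bond so that the acyl carbon is attacked by the ring-A carbon ortho to the ether oxygen and para to the methoxy group, giving a Wheland intermediate that loses a proton (intramolecular Friedel–Crafts acylation). The closest known reaction type is the cyclisation of 3-aryloxypropanoic acids or their chlorides to chroman-4-ones. Ring C closes as a six-membered ring by 6-exo-trig attack on the Lewis-acid-bound acyl chloride carbonyl, forming C4–C4a. No stereocentre is created; C3 should be retained because no base is present (no ketene), the reaction runs at −78 °C and the quench is neutral. Selectivity for C4a over C8 follows from para activation by the C7 methoxy group and from the crowding of C8 between two oxygen substituents, while C6 is blocked. The bulky TIPS group should keep the 2'-oxygen from attacking the acyl chloride (benzofuranone formation), and the monosubstituted allyl alkene should not be protonated by the HCl set free.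

Step 10
Reactants: 14 (3S)-6-allyl-7-methoxy-3-[4-methoxy-2-(triisopropylsilyloxy)phenyl]chroman-4-one; 15 2-methyl-2-butene
Product: 16 (3S)-7-methoxy-6-(3-methylbut-2-en-1-yl)-3-[4-methoxy-2-(triisopropylsilyloxy)phenyl]chroman-4-one
Conditions: Grubbs second-generation catalyst (5 mol%), 2-methyl-2-butene (excess), CH2Cl2, 40 °C, sealed vessel
Reagents that add atoms: none
Why: Olefin cross-metathesis of the terminal allyl group with excess 2-methyl-2-butene exchanges the CH2 terminus for an isopropylidene unit and releases propene, under neutral conditions that should not enolise C3.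

Step 11
Reactants: 16 (3S)-7-methoxy-6-(3-methylbut-2-en-1-yl)-3-[4-methoxy-2-(triisopropylsilyloxy)phenyl]chroman-4-one
Product: 17 (3S)-3-(2-hydroxy-4-methoxyphenyl)-7-methoxy-6-(3-methylbut-2-en-1-yl)chroman-4-one
Conditions: HF·pyridine, pyridine, THF, 0 °C to rt
Reagents that add atoms: none
Why: Fluoride-mediated cleavage of the aryl silyl ether under buffered, weakly acidic conditions should free the 2'-hydroxyl without a base strong enough to enolise C3 and without an acid strong enough to add to the prenyl alkene.

**Compound list**

1 | 2-bromo-5-methoxyphenol | COc1ccc(Br)c(O)c1 | starting material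
2 | (2-bromo-5-methoxyphenoxy)triisopropylsilane | COc1ccc(Br)c(O[Si](C(C)C)(C(C)C)C(C)C)c1 | intermediate
3 | diethyl malonate | CCOC(=O)CC(=O)OCC | starting material
4 | diethyl 2-[4-methoxy-2-(triisopropylsilyloxy)phenyl]malonate | CCOC(=O)C(C(=O)OCC)c1ccc(OC)cc1O[Si](C(C)C)(C(C)C)C(C)C | intermediate
5 | 2-[4-methoxy-2-(triisopropylsilyloxy)phenyl]propane-1,3-diol | COc1ccc(C(CO)CO)c(O[Si](C(C)C)(C(C)C)C(C)C)c1 | intermediate
6 | (2S)-3-hydroxy-2-[4-methoxy-2-(triisopropylsilyloxy)phenyl]propyl acetate | COc1ccc([C@@H](CO)COC(C)=O)c(O[Si](C(C)C)(C(C)C)C(C)C)c1 | intermediate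
7 | 4-bromo-3-methoxyphenol | COc1cc(O)ccc1Br | starting material
8 | allylboronic acid pinacol ester | C=CCB1OC(C)(C)C(C)(C)O1 | starting material
9 | 4-allyl-3-methoxyphenol | COc1cc(O)ccc1CC=C | intermediate
10 | (2S)-3-(4-allyl-3-methoxyphenoxy)-2-[4-methoxy-2-(triisopropylsilyloxy)phenyl]propyl acetate | COc1ccc([C@@H](COc2ccc(CC=C)c(OC)c2)COC(C)=O)c(O[Si](C(C)C)(C(C)C)C(C)C)c1 | intermediate
11 | (2R)-3-(4-allyl-3-methoxyphenoxy)-2-[4-methoxy-2-(triisopropylsilyloxy)phenyl]propan-1-ol | COc1ccc([C@@H](COc2ccc(CC=C)c(OC)c2)CO)c(O[Si](C(C)C)(C(C)C)C(C)C)c1 | intermediate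
12 | (2S)-3-(4-allyl-3-methoxyphenoxy)-2-[4-methoxy-2-(triisopropylsilyloxy)phenyl]propanoic acid | COc1ccc([C@@H](COc2ccc(CC=C)c(OC)c2)C(O)=O)c(O[Si](C(C)C)(C(C)C)C(C)C)c1 | intermediate
13 | (2S)-3-(4-allyl-3-methoxyphenoxy)-2-[4-methoxy-2-(triisopropylsilyloxy)phenyl]propanoyl chloride | COc1ccc([C@@H](COc2ccc(CC=C)c(OC)c2)C(Cl)=O)c(O[Si](C(C)C)(C(C)C)C(C)C)c1 | intermediate
14 | (3S)-6-allyl-7-methoxy-3-[4-methoxy-2-(triisopropylsilyloxy)phenyl]chroman-4-one | COc1ccc([C@H]2COc3cc(OC)c(CC=C)cc3C2=O)c(O[Si](C(C)C)(C(C)C)C(C)C)c1 | intermediate
15 | 2-methyl-2-butene | CC=C(C)C | starting material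
16 | (3S)-7-methoxy-6-(3-methylbut-2-en-1-yl)-3-[4-methoxy-2-(triisopropylsilyloxy)phenyl]chroman-4-one | COc1ccc([C@H]2COc3cc(OC)c(CC=C(C)C)cc3C2=O)c(O[Si](C(C)C)(C(C)C)C(C)C)c1 | intermediate
17 | (3S)-3-(2-hydroxy-4-methoxyphenyl)-7-methoxy-6-(3-methylbut-2-en-1-yl)chroman-4-one | COc1ccc([C@H]2COc3cc(OC)c(CC=C(C)C)cc3C2=O)c(O)c1 | target

**Step count and risks**

Total: 11 steps. Longest linear sequence: 10 steps (steps 1–4 and 6–11, from 1 to 17); step 5 is the only step of the side branch.

Steps most likely to fail:

1. Step 9. What may go wrong is transfer of the silyl group from the 2'-oxygen with closure of the acyl chloride to a benzofuranone, erosion of configuration at C3 through enol or ketene formation of the activated acid, or loss of CO from the acylium ion. The fallback forms the same C4–C4a bond by a carbanionic closure; it sets out from phenol 9 and monoacetate 6 and returns at 14. Phenol 9 is brominated with NBS in CH2Cl2 at −78 °C, ortho to the hydroxyl and para to the methoxy group, to give 4-allyl-2-bromo-5-methoxyphenol F1. Mitsunobu coupling of this phenol with 6 (PPh3, DIAD, THF) gives the bromo ether acetate F2, methanolysis (K2CO3 cat., MeOH, 0 °C) the bromo alcohol F3, and TEMPO/PhI(OAc)2 oxidation the bromo acid F4. Treatment of this acid with n-BuLi (2.1 equiv) in THF at −100 °C (Parham cyclisation: deprotonation of the acid, bromine–lithium exchange, addition of the aryllithium to the lithium carboxylate) and a cold acetic acid quench should deliver 14. No Lewis acid is present, the bromine fixes the site of ring closure, and the ketone is released from its dilithium gem-diolate only at the quench.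

2. Step 4. What may go wrong is poor discrimination between the two hydroxymethyl arms next to the bulky ortho-silyloxy group, acylation of the arm that leads to the wrong enantiomer, or over-acylation to the diacetate. The fallback replaces the enzyme by a chiral metal catalyst whose two enantiomers are both available; it sets out from diol 5 and returns at alcohol 11. Diol 5 is desymmetrised with a dinuclear zinc–ProPhenol catalyst (ligand enantiomer chosen for the S product, Et2Zn, vinyl benzoate, toluene, −15 °C) to give (2S)-3-hydroxy-2-[4-methoxy-2-(triisopropylsilyloxy)phenyl]propyl benzoate F5. Mitsunobu coupling with 9 gives the benzoate ether F6, and DIBAL-H in CH2Cl2 at −78 °C removes the benzoate to give 11.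

3. Step 2. What may go wrong is stalled coupling at the hindered, electron-rich ortho-silyloxy bromide, with protodebromination or silyl loss taking over on prolonged heating with base. The fallback builds the three-carbon unit without an enolate arylation; it sets out from bromide 2 and returns at diol 5. Bromine–lithium exchange on 2 (n-BuLi, THF, −78 °C) and inverse addition to diethyl oxalate gives the aryl glyoxylate F7, and Wittig methylenation (Ph3P=CH2, THF, 0 °C) gives the 2-arylacrylate F8. DIBAL-H reduction (CH2Cl2, −78 °C) then gives the 2-arylallyl alcohol F9. Hydroboration–oxidation (BH3·THF, then NaBO3·4H2O) places the second hydroxyl on the terminal carbon and gives 5.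

**Further compounds**

F1 | step 9 | 4-allyl-2-bromo-5-methoxyphenol | COc1cc(O)c(Br)cc1CC=C
F2 | step 9 | (2S)-3-(4-allyl-2-bromo-5-methoxyphenoxy)-2-[4-methoxy-2-(triisopropylsilyloxy)phenyl]propyl acetate | COc1ccc([C@@H](COc2cc(OC)c(CC=C)cc2Br)COC(C)=O)c(O[Si](C(C)C)(C(C)C)C(C)C)c1
F3 | step 9 | (2R)-3-(4-allyl-2-bromo-5-methoxyphenoxy)-2-[4-methoxy-2-(triisopropylsilyloxy)phenyl]propan-1-ol | COc1ccc([C@@H](COc2cc(OC)c(CC=C)cc2Br)CO)c(O[Si](C(C)C)(C(C)C)C(C)C)c1
F4 | step 9 | (2S)-3-(4-allyl-2-bromo-5-methoxyphenoxy)-2-[4-methoxy-2-(triisopropylsilyloxy)phenyl]propanoic acid | COc1ccc([C@@H](COc2cc(OC)c(CC=C)cc2Br)C(O)=O)c(O[Si](C(C)C)(C(C)C)C(C)C)c1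
F5 | step 4 | (2S)-3-hydroxy-2-[4-methoxy-2-(triisopropylsilyloxy)phenyl]propyl benzoate | COc1ccc([C@@H](CO)COC(=O)c2ccccc2)c(O[Si](C(C)C)(C(C)C)C(C)C)c1
F6 | step 4 | (2S)-3-(4-allyl-3-methoxyphenoxy)-2-[4-methoxy-2-(triisopropylsilyloxy)phenyl]propyl benzoate | COc1ccc([C@@H](COc2ccc(CC=C)c(OC)c2)COC(=O)c3ccccc3)c(O[Si](C(C)C)(C(C)C)C(C)C)c1
F7 | step 2 | ethyl 2-[4-methoxy-2-(triisopropylsilyloxy)phenyl]-2-oxoacetate | CCOC(=O)C(=O)c1ccc(OC)cc1O[Si](C(C)C)(C(C)C)C(C)C
F8 | step 2 | ethyl 2-[4-methoxy-2-(triisopropylsilyloxy)phenyl]acrylate | CCOC(=O)C(=C)c1ccc(OC)cc1O[Si](C(C)C)(C(C)C)C(C)C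
F9 | step 2 | 2-[4-methoxy-2-(triisopropylsilyloxy)phenyl]prop-2-en-1-ol | C=C(CO)c1ccc(OC)cc1O[Si](C(C)C)(C(C)C)C(C)C
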